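**Retrosynthetic overview** (target numbered as a 1H,3H-furo[3,4-c]furan: ring A = C1(hydroxy-dimethoxyphenyl)–O2–C3–C3a–C6a, ring B = C3a–C4(trimethoxyphenyl)–O5–C6–C6a)
1. Ring B is closed last at C4–O5 by SN1 etherification of a diol whose benzylic carbinol comes from an aryl Grignard reagent and a lactol (C4–aryl bond).
2. Ring A is not made five-membered: C1, C6a and C3a are first joined as a cyclopropane, which grows by two atoms (C3 and O2, a formyl group on C3a) in a Cloke–Wilson ring expansion that forms C1–O2.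
3. The cyclopropane and a γ-lactone (ring B with C4 as C=O) come from one intramolecular cyclopropanation of an open-chain cinnamyl 2-diazo-3-oxopropanoate. Order of ring formation: lactone and cyclopropane, then ring A by expansion in the same flask, then ring B re-closed as the ether.
4. Enabling feature: C1 carries an electron-rich aryl group (cation-stabilising donor) and C3a carries C3 and C4, both of which can stand at carbonyl level (double acceptor). Tied through C6a into a three-membered ring, this 1,3-donor/acceptor pair lets the C1–C3a bond heterolyse and re-close through the C3 oxygen.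
5. Stereocontrol: C6a by the chiral catalyst, C1 and C4 by trans (exo) capture of benzylic cations, C3a by cis ring fusion on hydrogenation; all centres follow from C6a.

Key step: step 6

Assumption: the sense of induction of the chiral cobalt porphyrin in step 6 is taken by analogy and not predicted; the catalyst enantiomer meant is the one that gives cyclopropane 7 with the (5R) configuration.

**Step 1**
Reactants: 1 3-hydroxy-4,5-dimethoxybenzaldehyde
Product: 2 3,4-dimethoxy-5-[(triisopropylsilyl)oxy]benzaldehyde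
Conditions: TIPSCl, imidazole, DMF, rt
Reagents that add atoms: chlorotriisopropylsilane, CC(C)[Si](Cl)(C(C)C)C(C)C
Why: Silyl ether protection of the only O–H group; an aryl TIPS ether should survive ylide, hydride, carbene, Lewis-acid and Grignard conditions and is removed by fluoride at the end.

**Step 2**
Reactants: 2 3,4-dimethoxy-5-[(triisopropylsilyl)oxy]benzaldehyde
Product: 3 ethyl (2E)-3-{3,4-dimethoxy-5-[(triisopropylsilyl)oxy]phenyl}prop-2-enoate
Conditions: Ph3P=CHCO2Et, toluene, 80 °C
Reagents that add atoms: ethyl (triphenylphosphoranylidene)acetate, CCOC(=O)C=P(c1ccccc1)(c1ccccc1)c1ccccc1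
Why: Wittig olefination with a stabilised ylide, which should give the E-enoate.

**Step 3**
Reactants: 3 ethyl (2E)-3-{3,4-dimethoxy-5-[(triisopropylsilyl)oxy]phenyl}prop-2-enoate
Product: 4 (2E)-3-{3,4-dimethoxy-5-[(triisopropylsilyl)oxy]phenyl}prop-2-en-1-ol
Conditions: iBu2AlH (2.2 equiv), CH2Cl2, −78 °C; aq. KNaC4H4O6 work-up
Reagents that add atoms: none
Why: 1,2-Reduction of the enoate by the aluminium hydride at low temperature should leave the E-alkene and the silyl ether untouched.

**Step 4**
Reactants: 4 (2E)-3-{3,4-dimethoxy-5-[(triisopropylsilyl)oxy]phenyl}prop-2-en-1-ol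
Product: 5 (2E)-3-{3,4-dimethoxy-5-[(triisopropylsilyl)oxy]phenyl}prop-2-en-1-yl diazoacetate
Conditions: TsNHN=CHCOCl, PhNMe2, CH2Cl2, 0 °C; then Et3N, 0 °C → rt
Reagents that add atoms: glyoxylic acid chloride p-toluenesulfonylhydrazone, Cc1ccc(cc1)S(=O)(=O)N/N=C/C(Cl)=O
Why: O-Acylation followed by base-induced loss of p-toluenesulfinate from the tosylhydrazone (Bamford–Stevens-type diazo formation) is the standard one-flask route to allylic diazoacetates.

**Step 5**
Reactants: 5 (2E)-3-{3,4-dimethoxy-5-[(triisopropylsilyl)oxy]phenyl}prop-2-en-1-yl diazoacetate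
Product: 6 (2E)-3-{3,4-dimethoxy-5-[(triisopropylsilyl)oxy]phenyl}prop-2-en-1-yl 2-diazo-3-oxopropanoate
Conditions: (chloromethylene)dimethyliminium chloride, CH2Cl2, 0 °C → rt; then aq. NaHCO3
Reagents that add atoms: (chloromethylene)dimethyliminium chloride, C[N+](C)=CCl.[Cl-]; water, O
Why: Vilsmeier–Haack-type C-formylation: the nucleophilic diazo carbon attacks the chloroiminium ion and hydrolysis of the iminium salt should give the acceptor/acceptor diazo compound, the alkene and arene being far less nucleophilic at 0 °C.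

**Step 6**
Reactants: 6 (2E)-3-{3,4-dimethoxy-5-[(triisopropylsilyl)oxy]phenyl}prop-2-en-1-yl 2-diazo-3-oxopropanoate
Product: 8 (3aR,4S)-4-{3,4-dimethoxy-5-[(triisopropylsilyl)oxy]phenyl}-3a,4-dihydro-1H,3H-furo[3,4-c]furan-1-one, via formyl cyclopropane lactone 7 (not isolated)
Conditions: [Co(3,5-DitBu-ChenPhyrin)] (2 mol%), toluene, rt; then Sc(OTf)3 (10 mol%), rt → 40 °C
Reagents that add atoms: none
Why: The cobalt porphyrin turns the diazo group of 6 into a cobalt-bound α-carbonyl radical that adds 5-exo-trig to the internal alkene carbon and so closes the γ-lactone, and the benzylic radical then closes the cyclopropane by 3-exo-tet substitution at the cobalt-bearing carbon to give 7. Sc(OTf)3 then chelates the formyl/lactone 1,3-dicarbonyl of 7 and heterolyses its C1–C6 bond, the only ring bond that joins the doubly acceptor-substituted carbon to the aryl-bearing donor carbon, and the benzylic cation is captured by the formyl oxygen in a five-membered O-closure (Cloke–Wilson rearrangement of a donor–acceptor cyclopropane), so that the three-membered ring grows by one carbon and one oxygen into the 2,3-dihydrofuran form of ring A. The closest known reaction types are the asymmetric intramolecular cyclopropanation of acceptor-substituted allyl diazoacetates by divalent-cobalt metalloradical catalysis and the Lewis-acid Cloke–Wilson ring expansion of 2-aryl-1-formylcyclopropane-1-carboxylates. C3a of 8 (C5 of 7) is set by the chiral porphyrin pocket in the radical addition and is not touched by the ring expansion, whereas C4 is formed anew in the cation capture under control of C3a, with the aryl group trans to the C3 methylene; reversible ionisation of this benzylic, vinylogous-ester C–O bond under Sc(OTf)3 should funnel any cis isomer to trans. Closure through the formyl oxygen rather than the lactone carbonyl is secured because the latter would need a bridgehead double bond in a bicyclo[2.2.1] frame, and the configurations of C1 and C6 of 7 do not matter because both centres are planarised.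

**Step 7**
Reactants: 8 (3aR,4S)-4-{3,4-dimethoxy-5-[(triisopropylsilyl)oxy]phenyl}-3a,4-dihydro-1H,3H-furo[3,4-c]furan-1-one
Product: 9 (3aR,4S,6aR)-4-{3,4-dimethoxy-5-[(triisopropylsilyl)oxy]phenyl}tetrahydro-1H,3H-furo[3,4-c]furan-1-one
Conditions: H2 (1 atm), 5% Rh/Al2O3, EtOAc, rt
Reagents that add atoms: none
Why: Heterogeneous syn-hydrogenation of the enol-ether double bond should set C6a cis to H-3a because only the cis-fused bicyclo[3.3.0] lactone is unstrained, and this centre, being α to the lactone carbonyl, can also be equilibrated to the cis isomer with base.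

**Step 8**
Reactants: 9 (3aR,4S,6aR)-4-{3,4-dimethoxy-5-[(triisopropylsilyl)oxy]phenyl}tetrahydro-1H,3H-furo[3,4-c]furan-1-one
Product: 10 (3aR,4S,6aR)-4-{3,4-dimethoxy-5-[(triisopropylsilyl)oxy]phenyl}tetrahydro-1H,3H-furo[3,4-c]furan-1-ol (both C1 epimers)
Conditions: iBu2AlH (1.1 equiv), CH2Cl2, −78 °C
Reagents that add atoms: none
Why: Partial reduction of the γ-lactone should stop at the tetrahedral aluminate at −78 °C and give the bicyclic lactol, whose anomeric configuration is irrelevant.

**Step 9**
Reactants: 10 (3aR,4S,6aR)-4-{3,4-dimethoxy-5-[(triisopropylsilyl)oxy]phenyl}tetrahydro-1H,3H-furo[3,4-c]furan-1-ol; 11 bromo(3,4,5-trimethoxyphenyl)magnesium (2.5 equiv)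
Product: 12 [(2S,3R,4R)-2-{3,4-dimethoxy-5-[(triisopropylsilyl)oxy]phenyl}-4-[hydroxy(3,4,5-trimethoxyphenyl)methyl]tetrahydrofuran-3-yl]methanol (both carbinol epimers)
Conditions: THF, 0 °C → rt; aq. NH4Cl
Reagents that add atoms: none
Why: Grignard addition to the hydroxy-aldehyde tautomer of the lactol (one equivalent is consumed by the O–H) installs the second aryl group; the carbinol configuration is irrelevant because this centre is ionised in the next step.

**Step 10**
Reactants: 12 [(2S,3R,4R)-2-{3,4-dimethoxy-5-[(triisopropylsilyl)oxy]phenyl}-4-[hydroxy(3,4,5-trimethoxyphenyl)methyl]tetrahydrofuran-3-yl]methanol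
Product: 13 (1S,3aR,4S,6aR)-1-{3,4-dimethoxy-5-[(triisopropylsilyl)oxy]phenyl}-4-(3,4,5-trimethoxyphenyl)tetrahydro-1H,3H-furo[3,4-c]furan
Conditions: BF3·OEt2 (0.3 equiv), 4 Å molecular sieves, CH2Cl2, −20 → 0 °C
Reagents that add atoms: none
Why: Acid-catalysed dehydrative SN1 etherification: both carbinol epimers should converge on one trimethoxybenzyl cation, and the cis-disposed primary hydroxyl closes ring B with the aryl group trans to C3 (exo), because the cation reacts in the conformer in which H-3a eclipses the aryl group and the oxygen arrives from the C6a side; Friedel–Crafts closure is excluded since the other aryl group lies on the opposite face.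

**Step 11**
Reactants: 13 (1S,3aR,4S,6aR)-1-{3,4-dimethoxy-5-[(triisopropylsilyl)oxy]phenyl}-4-(3,4,5-trimethoxyphenyl)tetrahydro-1H,3H-furo[3,4-c]furan
Product: 14 (1S,3aR,4S,6aR)-1-(3-hydroxy-4,5-dimethoxyphenyl)-4-(3,4,5-trimethoxyphenyl)tetrahydro-1H,3H-furo[3,4-c]furan
Conditions: Bu4NF, THF, 0 °C
Reagents that add atoms: none
Why: Fluoride cleavage of the aryl silyl ether under basic, non-ionising conditions should leave both benzylic ether stereocentres untouched.

**Compound list**
1 | 3-hydroxy-4,5-dimethoxybenzaldehyde | O=Cc1cc(OC)c(OC)c(O)c1 | starting material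
2 | 3,4-dimethoxy-5-[(triisopropylsilyl)oxy]benzaldehyde | O=Cc1cc(OC)c(OC)c(O[Si](C(C)C)(C(C)C)C(C)C)c1 | intermediate
3 | ethyl (2E)-3-{3,4-dimethoxy-5-[(triisopropylsilyl)oxy]phenyl}prop-2-enoate | CCOC(=O)/C=C/c1cc(OC)c(OC)c(O[Si](C(C)C)(C(C)C)C(C)C)c1 | intermediate
4 | (2E)-3-{3,4-dimethoxy-5-[(triisopropylsilyl)oxy]phenyl}prop-2-en-1-ol | OC/C=C/c1cc(OC)c(OC)c(O[Si](C(C)C)(C(C)C)C(C)C)c1 | intermediate
5 | (2E)-3-{3,4-dimethoxy-5-[(triisopropylsilyl)oxy]phenyl}prop-2-en-1-yl diazoacetate | [N-]=[N+]=CC(=O)OC/C=C/c1cc(OC)c(OC)c(O[Si](C(C)C)(C(C)C)C(C)C)c1 | intermediate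
6 | (2E)-3-{3,4-dimethoxy-5-[(triisopropylsilyl)oxy]phenyl}prop-2-en-1-yl 2-diazo-3-oxopropanoate | O=CC(=[N+]=[N-])C(=O)OC/C=C/c1cc(OC)c(OC)c(O[Si](C(C)C)(C(C)C)C(C)C)c1 | intermediate
7 | (1S,5R,6S)-6-{3,4-dimethoxy-5-[(triisopropylsilyl)oxy]phenyl}-2-oxo-3-oxabicyclo[3.1.0]hexane-1-carbaldehyde | O=C[C@]12[C@H](c3cc(OC)c(OC)c(O[Si](C(C)C)(C(C)C)C(C)C)c3)[C@H]1COC2=O | intermediate
8 | (3aR,4S)-4-{3,4-dimethoxy-5-[(triisopropylsilyl)oxy]phenyl}-3a,4-dihydro-1H,3H-furo[3,4-c]furan-1-one | COc1cc([C@H]2OC=C3[C@@H]2COC3=O)cc(O[Si](C(C)C)(C(C)C)C(C)C)c1OC | intermediate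
9 | (3aR,4S,6aR)-4-{3,4-dimethoxy-5-[(triisopropylsilyl)oxy]phenyl}tetrahydro-1H,3H-furo[3,4-c]furan-1-one | COc1cc([C@H]2OC[C@H]3[C@@H]2COC3=O)cc(O[Si](C(C)C)(C(C)C)C(C)C)c1OC | intermediate
10 | (3aR,4S,6aR)-4-{3,4-dimethoxy-5-[(triisopropylsilyl)oxy]phenyl}tetrahydro-1H,3H-furo[3,4-c]furan-1-ol (both C1 epimers) | COc1cc([C@H]2OC[C@H]3[C@@H]2COC3O)cc(O[Si](C(C)C)(C(C)C)C(C)C)c1OC | intermediate
11 | bromo(3,4,5-trimethoxyphenyl)magnesium | COc1cc([Mg]Br)cc(OC)c1OC | starting material
12 | [(2S,3R,4R)-2-{3,4-dimethoxy-5-[(triisopropylsilyl)oxy]phenyl}-4-[hydroxy(3,4,5-trimethoxyphenyl)methyl]tetrahydrofuran-3-yl]methanol (both carbinol epimers) | COc1cc([C@H]2OC[C@H](C(O)c3cc(OC)c(OC)c(OC)c3)[C@@H]2CO)cc(O[Si](C(C)C)(C(C)C)C(C)C)c1OC | intermediate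
13 | (1S,3aR,4S,6aR)-1-{3,4-dimethoxy-5-[(triisopropylsilyl)oxy]phenyl}-4-(3,4,5-trimethoxyphenyl)tetrahydro-1H,3H-furo[3,4-c]furan | COc1cc([C@H]2OC[C@H]3[C@@H]2CO[C@@H]3c2cc(OC)c(OC)c(OC)c2)cc(O[Si](C(C)C)(C(C)C)C(C)C)c1OC | intermediate
14 | (1S,3aR,4S,6aR)-1-(3-hydroxy-4,5-dimethoxyphenyl)-4-(3,4,5-trimethoxyphenyl)tetrahydro-1H,3H-furo[3,4-c]furan | COc1cc([C@H]2OC[C@H]3[C@@H]2CO[C@@H]3c2cc(OC)c(OC)c(OC)c2)cc(O)c1OC | target

Total step count: 11. Longest linear sequence: 11 steps (1 → 14).

**Steps most likely to fail**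

Step 6. The radical cyclopropanation may proceed with low enantioselectivity or lose material to carbene dimerisation, and the benzylic cation may lose a proton instead of closing through oxygen. The fallback separates the asymmetric step from the ring expansion and sets out from diazoacetate 5. Intramolecular cyclopropanation with Rh2(4R-MPPIM)4 (or its enantiomer, as the sense requires) in CH2Cl2 should give the bicyclic lactone (1S,5R,6R)-6-{3,4-dimethoxy-5-[(triisopropylsilyl)oxy]phenyl}-3-oxabicyclo[3.1.0]hexan-2-one F1. Deprotonation at C1 with LiN(SiMe3)2 in THF at −78 °C and C-formylation with 2,2,2-trifluoroethyl formate, which can only enter on the exo face, should give cyclopropane 7. Treatment with Sc(OTf)3 then brings the route back at 8.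

Step 10. The cation capture may show poor facial selectivity (endo aryl), or the acid may ionise the other benzylic C–O bond and scramble C1. The fallback forms the C4–aryl bond on a closed ring and sets out from lactol 10. Acetylation (Ac2O, pyridine) should give the lactol acetate (3aR,4S,6aR)-4-{3,4-dimethoxy-5-[(triisopropylsilyl)oxy]phenyl}tetrahydro-1H,3H-furo[3,4-c]furan-1-yl acetate F2. Transmetalation of 11 with ZnBr2 gives bromo(3,4,5-trimethoxyphenyl)zinc F3. With BF3·OEt2 in CH2Cl2 at −78 °C, F3 should add to the bicyclic oxocarbenium ion from F2 on its convex face, placing the aryl group exo. The route comes back at 13 without passing through 12.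

Step 7. Hydrogenolysis of the benzylic C4–O5 bond may compete with alkene saturation, or hydrogen may add to the wrong face. The fallback is an ionic hydrogenation that sets out from 8: Et3SiH and CF3CO2H in CH2Cl2 at 0 °C should protonate C6a and deliver hydride to the C6 oxocarbenium ion, the cis ring fusion being the thermodynamic outcome. The route comes back at 9; new compound: none F0.

**Further compounds**
F1 | step 6 | (1S,5R,6R)-6-{3,4-dimethoxy-5-[(triisopropylsilyl)oxy]phenyl}-3-oxabicyclo[3.1.0]hexan-2-one | O=C1OC[C@@H]2[C@@H](c3cc(OC)c(OC)c(O[Si](C(C)C)(C(C)C)C(C)C)c3)[C@H]12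
F2 | step 10 | (3aR,4S,6aR)-4-{3,4-dimethoxy-5-[(triisopropylsilyl)oxy]phenyl}tetrahydro-1H,3H-furo[3,4-c]furan-1-yl acetate | COc1cc([C@H]2OC[C@H]3[C@@H]2COC3OC(C)=O)cc(O[Si](C(C)C)(C(C)C)C(C)C)c1OC
F3 | step 10 | bromo(3,4,5-trimethoxyphenyl)zinc | COc1cc([Zn]Br)cc(OC)c1OC
F0 | step 7 | none | none
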